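**Retrosynthetic overview** (ring locants as in the target name: C1 carries the acetate, C2 the side chain, C3 is the vinylic CH, C4 the gem-dimethyl carbon, C5 the CHBr, C6 the CH2)
- Both C–Br bonds come last from carbinols by Appel inversion (C5 first, the labile allylic side-chain bromide at the very end), and the acetate comes from a Mitsunobu inversion at C1.
- The C5 carbinol comes from enantioselective conjugate borylation/oxidation of a 2-substituted 4,4-dimethylcyclohexa-2,5-dienone; C1 is then set by substrate-controlled Luche reduction.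
- The dienone, the only carbocycle of the target, is made in one operation from a 2-substituted 3-ethoxycyclobutanone and the silyl enol ether of isobutyraldehyde (formal [4+2]: bonds C4–C5 and C2–C3, the latter becoming C2=C3). The four-membered ring is formed first and is opened in the step that closes the six-membered ring.
- Enabling feature: C2–C1(O)–C6–C5(heteroatom), with C6 a plain CH2, is the 1,4-zwitterion stored in a strained β-alkoxy cyclobutanone, and the remaining C3(H)=/C4(CH3)2 pair is exactly the enol of isobutyraldehyde.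
- The side chain, C2 and C1 come from the chiral pool: ethyl (3R)-4-chloro-3-hydroxybutanoate, via its ketene and a [2+2] with ethyl vinyl ether.

Key step: step 4

Assumption: the antipode of the ferrocenyl bisphosphine in step 5 is the one that delivers boron to the ring face giving 5R; if the facial sense proves opposite, the enantiomeric ligand is used.

**Step 1**
Reactants: 1 ethyl (3R)-4-chloro-3-hydroxybutanoate
Product: 2 ethyl (3R)-3-[(tert-butyldimethylsilyl)oxy]-4-chlorobutanoate
Conditions: TBSCl, imidazole, DMF, 0 °C to rt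
Reagents that add atoms: tert-butyldimethylsilyl chloride, CC(C)(C)[Si](C)(C)Cl
Why: Standard silyl ether formation at the secondary alcohol; the stereocentre (the later side-chain CHBr carbon) is not touched.

**Step 2**
Reactants: 2 ethyl (3R)-3-[(tert-butyldimethylsilyl)oxy]-4-chlorobutanoate
Product: 3 (3R)-3-[(tert-butyldimethylsilyl)oxy]-4-chlorobutanoic acid
Conditions: LiOH·H2O, THF/H2O, 0 °C; cold 1 M HCl to pH 3, used at once
Reagents that add atoms: lithium hydroxide, [Li+].[OH-]
Why: Ester saponification at low temperature, which the hindered silyl ether and the primary chloride should survive; the acid is not stored, to avoid lactonisation onto the chloride.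

**Step 3**
Reactants: 3 (3R)-3-[(tert-butyldimethylsilyl)oxy]-4-chlorobutanoic acid; 4 ethyl vinyl ether
Product: 7 2-[(1R)-1-[(tert-butyldimethylsilyl)oxy]-2-chloroethyl]-3-ethoxycyclobutan-1-one (mixture of ring diastereomers), via acid chloride 5 (not isolated), via ketene 6 (not isolated)
Conditions: (COCl)2, DMF (cat.), CH2Cl2, 0 °C to rt, evaporate; then 4 (5 equiv), Et3N, MeCN, reflux, slow addition of 5
Reagents that add atoms: none
Why: Acid chloride formation, dehydrochlorination to the monoalkylketene and thermal ketene–enol ether [2+2] cycloaddition, in which the ketene carbonyl carbon bonds to the CH2 of the vinyl ether (ethoxy at C3, side chain at C2); the two ring stereocentres form without control and are erased in step 4.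

**Step 4**
Reactants: 7 2-[(1R)-1-[(tert-butyldimethylsilyl)oxy]-2-chloroethyl]-3-ethoxycyclobutan-1-one; 8 2-methyl-1-(trimethylsilyloxy)prop-1-ene
Product: 11 2-[(1R)-1-[(tert-butyldimethylsilyl)oxy]-2-chloroethyl]-4,4-dimethylcyclohexa-2,5-dien-1-one, via cycloadduct 9 (not isolated), via ethoxy enone 10 (not isolated)
Conditions: 8 (1.5 equiv), EtAlCl2 (1.2 equiv), CH2Cl2, −78 °C; cold 1 M HCl wash; crude 9 with p-TsOH·H2O (10 mol %), toluene, 50 °C
Reagents that add atoms: none
Why: EtAlCl2 binds the ketone of 7 and the strained bond between the side-chain-bearing α-carbon and the ethoxy-bearing carbon heterolyses to a zwitterion (aluminium enolate and ethoxycarbenium ion). The dimethyl-substituted carbon of 8 adds to the oxocarbenium ion (Mukaiyama-type addition, which makes the quaternary C4 and the C4–C5 bond), and the new silyloxycarbenium ion is trapped by the enolate carbon in a 6-(enolendo)-exo-trig aldol closure (C2–C3 bond) to give 9. Acid then removes Me3SiOH across C2–C3 and EtOH across C5–C6 by enol-mediated β-elimination, giving the cross-conjugated dienone. The closest known reaction type is the Lewis-acid-promoted formal [4+2] cycloaddition of 3-alkoxycyclobutanones with silyl enol ethers. The stereocentres formed at C2, C3 and C5 of 9 are not controlled and are all removed by the two eliminations, while the side-chain centre is not involved. The step needs cleavage of the ring bond to the substituted α-carbon rather than to the CH2, and loss of the ring trimethylsilyloxy group rather than the side-chain silyloxy group: the first should be secured by the more substituted, better stabilised enolate, the second by the much higher acid lability of the trimethylsilyl ether and by the fact that C2 carries no hydrogen once C2=C3 exists.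

**Step 5**
Reactants: 11 2-[(1R)-1-[(tert-butyldimethylsilyl)oxy]-2-chloroethyl]-4,4-dimethylcyclohexa-2,5-dien-1-one
Product: 13 (5R)-2-[(1R)-1-[(tert-butyldimethylsilyl)oxy]-2-chloroethyl]-5-hydroxy-4,4-dimethylcyclohex-2-en-1-one, via boryl ketone 12 (not isolated)
Conditions: B2pin2 (1.1 equiv), CuCl (5 mol %), NaOtBu (5 mol %), (R)-1-[(S)-2-(diphenylphosphino)ferrocenyl]ethyldicyclohexylphosphine (6 mol %), MeOH (2 equiv), THF, 0 °C; then NaBO3·4H2O, THF/H2O, rt
Reagents that add atoms: sodium perborate, [Na+].[Na+].O[B-]1(O)OO[B-](O)(O)OO1 (oxygen of the new hydroxyl); bis(pinacolato)diboron, CC1(C)OB(OC1(C)C)B1OC(C)(C)C(C)(C)O1 (boryl group of 12 only)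
Why: Copper-catalysed enantioselective conjugate borylation of the α-unsubstituted enone (the α-substituted C2=C3 enone should react far more slowly), followed by stereoretentive C–B oxidation; the chiral ligand sets C5 as R.

**Step 6**
Reactants: 13 (5R)-2-[(1R)-1-[(tert-butyldimethylsilyl)oxy]-2-chloroethyl]-5-hydroxy-4,4-dimethylcyclohex-2-en-1-one
Product: 14 (1S,5R)-2-[(1R)-1-[(tert-butyldimethylsilyl)oxy]-2-chloroethyl]-4,4-dimethylcyclohex-2-ene-1,5-diol
Conditions: NaBH4, CeCl3·7H2O, MeOH, −78 °C
Reagents that add atoms: none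
Why: Luche 1,2-reduction; hydride should add to the face away from a syn-axial C5 oxygen (or axially when that oxygen is equatorial), so the C5 stereocentre directs formation of the cis-1,5-diol (1S), as is usual for 5-substituted cyclohexenones.

**Step 7**
Reactants: 14 (1S,5R)-2-[(1R)-1-[(tert-butyldimethylsilyl)oxy]-2-chloroethyl]-4,4-dimethylcyclohex-2-ene-1,5-diol
Product: 15 (1R,5R)-2-[(1R)-1-[(tert-butyldimethylsilyl)oxy]-2-chloroethyl]-5-hydroxy-4,4-dimethylcyclohex-2-en-1-yl acetate
Conditions: AcOH, PPh3, DIAD, THF, 0 °C to rt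
Reagents that add atoms: acetic acid, CC(=O)O
Why: Mitsunobu esterification, in which only the allylic C1 carbinol can be displaced (the C5 carbinol is neopentylic), so SN2 inversion gives the 1R acetate trans to the C5 hydroxyl; SN2′ attack at C3 is blocked by the adjacent quaternary C4.

**Step 8**
Reactants: 15 (1R,5R)-2-[(1R)-1-[(tert-butyldimethylsilyl)oxy]-2-chloroethyl]-5-hydroxy-4,4-dimethylcyclohex-2-en-1-yl acetate
Product: 16 (1R,5S)-5-bromo-2-[(1R)-1-[(tert-butyldimethylsilyl)oxy]-2-chloroethyl]-4,4-dimethylcyclohex-2-en-1-yl acetate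
Conditions: CBr4 (3 equiv), PPh3 (3 equiv), 1,2-dichloroethane, 60 °C
Reagents that add atoms: carbon tetrabromide, BrC(Br)(Br)Br
Why: Appel bromination with SN2 inversion at the neopentylic secondary carbinol, a displacement that is slow next to a quaternary carbon and therefore run hot, and which should give the 5S bromide cis to the acetate.

**Step 9**
Reactants: 16 (1R,5S)-5-bromo-2-[(1R)-1-[(tert-butyldimethylsilyl)oxy]-2-chloroethyl]-4,4-dimethylcyclohex-2-en-1-yl acetate
Product: 17 (1R,5S)-5-bromo-2-[(1R)-2-chloro-1-hydroxyethyl]-4,4-dimethylcyclohex-2-en-1-yl acetate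
Conditions: HF·pyridine, pyridine, THF, 0 °C to rt; used directly
Reagents that add atoms: none
Why: Fluoride-mediated desilylation under weakly acidic conditions, so that no alkoxide is formed that could close an epoxide onto the chloride or shift the acetyl group.

**Step 10**
Reactants: 17 (1R,5S)-5-bromo-2-[(1R)-2-chloro-1-hydroxyethyl]-4,4-dimethylcyclohex-2-en-1-yl acetate
Product: 18 (1R,5S)-5-bromo-2-[(1S)-1-bromo-2-chloroethyl]-4,4-dimethylcyclohex-2-en-1-yl acetate
Conditions: CBr4 (1.5 equiv), PPh3 (1.5 equiv), CH2Cl2, −20 to 0 °C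
Reagents that add atoms: carbon tetrabromide, BrC(Br)(Br)Br
Why: Appel bromination of the secondary allylic carbinol at low temperature with SN2 inversion (side-chain 1R to 1S); SN2′ attack at C3 is blocked by the quaternary C4, and the bromide is made last because it is the most labile group.

**Compound list**
1 | ethyl (3R)-4-chloro-3-hydroxybutanoate | CCOC(=O)C[C@@H](O)CCl | starting material
2 | ethyl (3R)-3-[(tert-butyldimethylsilyl)oxy]-4-chlorobutanoate | CCOC(=O)C[C@@H](O[Si](C)(C)C(C)(C)C)CCl | intermediate
3 | (3R)-3-[(tert-butyldimethylsilyl)oxy]-4-chlorobutanoic acid | OC(=O)C[C@@H](O[Si](C)(C)C(C)(C)C)CCl | intermediate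
4 | ethyl vinyl ether | C=COCC | starting material
5 | (3R)-3-[(tert-butyldimethylsilyl)oxy]-4-chlorobutanoyl chloride (not isolated) | ClC(=O)C[C@@H](O[Si](C)(C)C(C)(C)C)CCl | intermediate
6 | (3R)-3-[(tert-butyldimethylsilyl)oxy]-4-chlorobut-1-en-1-one, the monoalkylketene (not isolated) | O=C=C[C@@H](O[Si](C)(C)C(C)(C)C)CCl | intermediate
7 | 2-[(1R)-1-[(tert-butyldimethylsilyl)oxy]-2-chloroethyl]-3-ethoxycyclobutan-1-one, mixture of ring diastereomers | O=C1CC(OCC)C1[C@@H](O[Si](C)(C)C(C)(C)C)CCl | intermediate
8 | 2-methyl-1-(trimethylsilyloxy)prop-1-ene (silyl enol ether of isobutyraldehyde) | CC(C)=CO[Si](C)(C)C | starting material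
9 | 2-[(1R)-1-[(tert-butyldimethylsilyl)oxy]-2-chloroethyl]-5-ethoxy-4,4-dimethyl-3-(trimethylsilyloxy)cyclohexan-1-one, diastereomer mixture (not isolated) | O=C1CC(OCC)C(C)(C)C(O[Si](C)(C)C)C1[C@@H](O[Si](C)(C)C(C)(C)C)CCl | intermediate
10 | 2-[(1R)-1-[(tert-butyldimethylsilyl)oxy]-2-chloroethyl]-5-ethoxy-4,4-dimethylcyclohex-2-en-1-one, both C5 epimers (not isolated) | O=C1CC(OCC)C(C)(C)C=C1[C@@H](O[Si](C)(C)C(C)(C)C)CCl | intermediate
11 | 2-[(1R)-1-[(tert-butyldimethylsilyl)oxy]-2-chloroethyl]-4,4-dimethylcyclohexa-2,5-dien-1-one | O=C1C=CC(C)(C)C=C1[C@@H](O[Si](C)(C)C(C)(C)C)CCl | intermediate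
12 | (5R)-2-[(1R)-1-[(tert-butyldimethylsilyl)oxy]-2-chloroethyl]-4,4-dimethyl-5-(4,4,5,5-tetramethyl-1,3,2-dioxaborolan-2-yl)cyclohex-2-en-1-one (not isolated) | O=C1C[C@@H](B2OC(C)(C)C(C)(C)O2)C(C)(C)C=C1[C@@H](O[Si](C)(C)C(C)(C)C)CCl | intermediate
13 | (5R)-2-[(1R)-1-[(tert-butyldimethylsilyl)oxy]-2-chloroethyl]-5-hydroxy-4,4-dimethylcyclohex-2-en-1-one | O=C1C[C@@H](O)C(C)(C)C=C1[C@@H](O[Si](C)(C)C(C)(C)C)CCl | intermediate
14 | (1S,5R)-2-[(1R)-1-[(tert-butyldimethylsilyl)oxy]-2-chloroethyl]-4,4-dimethylcyclohex-2-ene-1,5-diol (cis-diol) | O[C@H]1C[C@@H](O)C(C)(C)C=C1[C@@H](O[Si](C)(C)C(C)(C)C)CCl | intermediate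
15 | (1R,5R)-2-[(1R)-1-[(tert-butyldimethylsilyl)oxy]-2-chloroethyl]-5-hydroxy-4,4-dimethylcyclohex-2-en-1-yl acetate | CC(=O)O[C@@H]1C[C@@H](O)C(C)(C)C=C1[C@@H](O[Si](C)(C)C(C)(C)C)CCl | intermediate
16 | (1R,5S)-5-bromo-2-[(1R)-1-[(tert-butyldimethylsilyl)oxy]-2-chloroethyl]-4,4-dimethylcyclohex-2-en-1-yl acetate | CC(=O)O[C@@H]1C[C@H](Br)C(C)(C)C=C1[C@@H](O[Si](C)(C)C(C)(C)C)CCl | intermediate
17 | (1R,5S)-5-bromo-2-[(1R)-2-chloro-1-hydroxyethyl]-4,4-dimethylcyclohex-2-en-1-yl acetate | CC(=O)O[C@@H]1C[C@H](Br)C(C)(C)C=C1[C@@H](O)CCl | intermediate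
18 | (1R,5S)-5-bromo-2-[(1S)-1-bromo-2-chloroethyl]-4,4-dimethylcyclohex-2-en-1-yl acetate | CC(=O)O[C@@H]1C[C@H](Br)C(C)(C)C=C1[C@H](Br)CCl | target

**Step count and risks**
Total step count: 10. Longest linear sequence: 10 steps (from 1; compounds 4 and 8 are purchased).

Steps most likely to fail:

1. Step 4. The four-membered ring may open on its unsubstituted side, giving the regioisomeric ring. The side-chain silyloxy group may also be lost by β-elimination, either from the aluminium enolate or during the acid stage, and the silyl ether may be cleaved by the acid. The fallback sets out from 2 and comes back at 11, making the same two ring bonds by a Robinson-type enamine annulation. Ester 2 with MeNH(OMe)·HCl and iPrMgCl gives the Weinreb amide F1. CH2=CHMgBr converts it to the vinyl ketone F2. Isobutyraldehyde with catalytic pyrrolidine, then AcOH in warm toluene (Michael addition and aldol condensation), gives the enone F3. Dehydrogenation with 2-iodoxybenzoic acid in DMSO (or a Saegusa–Ito oxidation with Pd(OAc)2) gives 11.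

2. Step 8. Displacement at the carbon next to the quaternary centre is slow, so participation of the trans-1,3 acetate, elimination toward C6 or a methyl shift may compete with direct inversion. The fallback sets out from 12 (isolated by leaving out the perborate oxidation in step 5) and comes back at 16, replacing the C–O displacement by a stereospecific C–B to C–Br exchange. Corey–Bakshi–Shibata reduction of 12 with (S)-2-methyl-CBS-oxazaborolidine and BH3·SMe2 gives the hydroxy boronate F4 (1R, hydroxyl trans to boron). 3,5-Bis(trifluoromethyl)phenyllithium (2.2 equiv) at −78 °C, then N-bromosuccinimide, brominates the boronate complex with inversion to the bromo alcohol F5. Acetylation with Ac2O and pyridine gives 16.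

3. Step 5. Facial selectivity may be poor, or boron may add at the wrong enone, since both β-carbons adjoin the quaternary carbon. The fallback sets out from 11 and comes back at 13. Amine-catalysed asymmetric nucleophilic epoxidation of the unsubstituted enone (9-amino-9-deoxy-epi-quinine salt, aqueous H2O2) gives the epoxy ketone F6. Reductive opening at the α-carbon with Na[PhSeB(OEt)3] (from PhSeSePh and NaBH4 in EtOH, with AcOH) gives 13.

**Further compounds**
F1 | step 4 | (3R)-3-[(tert-butyldimethylsilyl)oxy]-4-chloro-N-methoxy-N-methylbutanamide | CON(C)C(=O)C[C@@H](O[Si](C)(C)C(C)(C)C)CCl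
F2 | step 4 | (5R)-5-[(tert-butyldimethylsilyl)oxy]-6-chlorohex-1-en-3-one | C=CC(=O)C[C@@H](O[Si](C)(C)C(C)(C)C)CCl
F3 | step 4 | 2-[(1R)-1-[(tert-butyldimethylsilyl)oxy]-2-chloroethyl]-4,4-dimethylcyclohex-2-en-1-one | O=C1CCC(C)(C)C=C1[C@@H](O[Si](C)(C)C(C)(C)C)CCl
F4 | step 8 | (1R,5R)-2-[(1R)-1-[(tert-butyldimethylsilyl)oxy]-2-chloroethyl]-4,4-dimethyl-5-(4,4,5,5-tetramethyl-1,3,2-dioxaborolan-2-yl)cyclohex-2-en-1-ol | O[C@@H]1C[C@@H](B2OC(C)(C)C(C)(C)O2)C(C)(C)C=C1[C@@H](O[Si](C)(C)C(C)(C)C)CCl
F5 | step 8 | (1R,5S)-5-bromo-2-[(1R)-1-[(tert-butyldimethylsilyl)oxy]-2-chloroethyl]-4,4-dimethylcyclohex-2-en-1-ol | O[C@@H]1C[C@H](Br)C(C)(C)C=C1[C@@H](O[Si](C)(C)C(C)(C)C)CCl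
F6 | step 5 | 2-[(1R)-1-[(tert-butyldimethylsilyl)oxy]-2-chloroethyl]-5,6-epoxy-4,4-dimethylcyclohex-2-en-1-one, oxirane oxygen on the face of the later 5R hydroxyl | O=C1[C@H]2O[C@H]2C(C)(C)C=C1[C@@H](O[Si](C)(C)C(C)(C)C)CCl
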